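**Retrosynthetic overview**

1. Feature: the skeleton is two chalcones joined α-carbon to α-carbon. The methine between the aryl ketone C=O and chromone C3 (the only stereocentre) is the α-carbon of the methoxy half, chromone C3 and C2 are the α- and β-carbons of the dihydroxy half, and the second 4-hydroxyphenyl ring on the diarylmethyl carbon has moved there from chromone C2.
2. 13 ⇒ 12: the two phenol oxygens that take no part in the cascade (the ortho-oxygen of the methoxyphenyl ketone and chromone O7) are bridged by an (R,R)-1,3-phenylenebis(ethane-1,1-diyl) tether, cut last by hydrogenolysis.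
3. 12 ⇒ 8 (key): oxidation of the tethered bis-chalcone joins the two α-carbons (methine–C3 bond, 17-membered ring), then O1–C2 closes the pyranone ring and a 1,4-aryl shift through a spiro-cyclopentane builds the diarylmethyl carbon.
4. 8 ⇒ tethered bis-acetophenone 6 + 4-hydroxybenzaldehyde (twofold Claisen–Schmidt); 6 ⇒ (S,S)-diol 2 + paeonol + 2',4'-dihydroxyacetophenone (two Mitsunobu etherifications); 2 ⇒ 1,3-diacetylbenzene.
5. Ring order: macrocycle (C–C coupling), pyranone ring, transient spiro ring (opened again in the same step); the tether is removed at the end.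

Key step: step 5

Assumption: which hand of the tether favours the (R)-methine cannot be told in advance; the route is written with the (R,R)-tether, and if that hand favours the (S)-methine, the (R,R)-diol from the mirror-image catalyst is carried through the same steps.

**Route**

Step 1
Reactants: 1 1,3-diacetylbenzene
Product: 2 (1S,1'S)-1,1'-(1,3-phenylene)di(ethan-1-ol)
Conditions: RuCl[(S,S)-TsDPEN](p-cymene) (1 mol%), HCO2H/Et3N (5:2), 28 °C
Reagents that add atoms: none
Why: Noyori asymmetric transfer hydrogenation: the chiral hydride formed from RuCl[(S,S)-TsDPEN](p-cymene) and formic acid should reduce each aryl methyl ketone from the same face, so that the catalyst sets both carbinol centres as (S), the second reduction raising the enantiomeric purity of the diol at the cost of a little meso isomer that is removed by crystallisation.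

Step 2
Reactants: 2 (1S,1'S)-1,1'-(1,3-phenylene)di(ethan-1-ol) (threefold excess, surplus recovered); 3 paeonol
Product: 4 1-{2-[(1R)-1-{3-[(1S)-1-hydroxyethyl]phenyl}ethoxy]-4-methoxyphenyl}ethanone
Conditions: PPh3, DIAD, THF, 0 °C to rt
Reagents that add atoms: none
Why: Mitsunobu etherification: the oxyphosphonium ion of one carbinol of the excess C2-symmetric diol is displaced by the phenoxide of 3 in an SN2 reaction, so the new ether centre is set as (R) by inversion of the (S)-carbinol while the second carbinol stays free.

Step 3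
Reactants: 4 1-{2-[(1R)-1-{3-[(1S)-1-hydroxyethyl]phenyl}ethoxy]-4-methoxyphenyl}ethanone; 5 2',4'-dihydroxyacetophenone
Product: 6 1-{2-[(1R)-1-{3-[(1R)-1-(4-acetyl-3-hydroxyphenoxy)ethyl]phenyl}ethoxy]-4-methoxyphenyl}ethanone (tethered bis-acetophenone)
Conditions: PPh3, DIAD, THF, 0 °C to rt
Reagents that add atoms: none
Why: Mitsunobu etherification: only the 4-OH of 5 is acidic and unhindered enough to react, its 2-OH being hydrogen-bonded to the acetyl group, and SN2 inversion of the remaining (S)-carbinol sets the second (R)-ether centre.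

Step 4
Reactants: 6 tethered bis-acetophenone; 7 4-hydroxybenzaldehyde (2.5 equiv)
Product: 8 tethered bis-chalcone, (E)-1-{2-[(1R)-1-{3-[(1R)-1-{3-hydroxy-4-[(E)-3-(4-hydroxyphenyl)prop-2-enoyl]phenoxy}ethyl]phenyl}ethoxy]-4-methoxyphenyl}-3-(4-hydroxyphenyl)prop-2-en-1-one
Conditions: KOH (50% aq.), EtOH, rt; then 1 M HCl to pH 4
Reagents that add atoms: none
Why: Twofold Claisen–Schmidt condensation: each methyl ketone enolate adds to the aldehyde and E1cB loss of water gives the (E)-enone, the benzylic ether tether is inert to hydroxide, and acidification returns the phenols and the open 2'-hydroxychalcone.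

Step 5
Reactants: 8 tethered bis-chalcone
Product: 12 tether-bridged (R)-chromone macrocycle, via bis(quinone methide) 9 (not isolated), via flavanone quinone methide 10 (not isolated), via spirodienone 11 (not isolated)
Conditions: Ag2O (1.1 equiv), 4 Å MS, CH2Cl2/acetone (4:1), 1 mM, rt, dark; filter; then PPTS (0.2 equiv), rt; methine epimers separated on silica
Reagents that add atoms: none
Why: Proposed new method: Ag2O takes one electron and one proton from each 4-hydroxyphenyl group of 8, and the two phenoxyl radicals, whose spin reaches the enone α-carbons, should combine there to form the methine–C3 bond of bis(quinone methide) 9, a radical–radical macrocyclisation that closes the 17-membered ring. The chelated 2'-OH of the dihydroxy half then adds to its own quinone methide carbon (6-exo-trig oxa-1,6-addition, O1–C2 bond, pyranone ring) to give 10, the 2-(4-hydroxyphenyl) ring of 10 attacks the second quinone methide carbon through its ipso carbon (5-exo-trig, aryl–CH bond) to give spirodienone 11, and acid-assisted cleavage of the C2–spiro bond with loss of H3 from the oxocarbenium ion gives the chromone and leaves both 4-hydroxyphenyl rings on one carbon. The closest known reaction type is the oxidative coupling of para-hydroxycinnamyl phenols at their side-chain carbons with internal trapping of the quinone methides (lignan-type 8–8 dimerisation); neither a chalcone pair nor a tethered macrocyclic version nor the following aryl shift has been shown. The methine next to the ketone, the only stereocentre that survives, is set in the C–C coupling, where the (R)-1-arylethyl ether on the ortho-oxygen of the methoxy half and the tether make the two faces of that α-carbon diastereotopic; the sense and size of the induction cannot be predicted, so the two methine epimers of 12, being diastereomers, are separated by chromatography. The step needs cross- over homo-coupling (secured by the tether and high dilution), α-to-α over α-to-ring-carbon or α-to-oxygen coupling (α-to-α closes the smallest ring, the other modes need 21 or more ring atoms) and ring closure of one half only (the ortho-oxygen of the methoxy half is an ether, so the methyl ether ends up on the open-chain ketone).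

Step 6
Reactants: 12 tether-bridged (R)-chromone macrocycle
Product: 13 7-hydroxy-3-[(2R)-3-(2-hydroxy-4-methoxyphenyl)-1,1-bis(4-hydroxyphenyl)-3-oxopropan-2-yl]-4H-chromen-4-one (target)
Conditions: H2 (1 atm), Pd/C (10%), EtOAc/MeOH (1:1), rt
Reagents that add atoms: none
Why: Hydrogenolysis of the two benzylic C–O bonds over Pd/C frees both phenols and releases the tether as a hydrocarbon in a neutral medium that leaves the enolisable (R)-methine untouched, the reaction being stopped after two equivalents of H2 so that the chromone C2=C3 bond and the aryl ketone should survive.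

**Compound list**

1 | 1,3-diacetylbenzene | CC(=O)c1cccc(C(C)=O)c1 | starting material
2 | (1S,1'S)-1,1'-(1,3-phenylene)di(ethan-1-ol) | C[C@H](O)c1cccc([C@H](C)O)c1 | intermediate
3 | paeonol, 1-(2-hydroxy-4-methoxyphenyl)ethanone | CC(=O)c1ccc(OC)cc1O | starting material
4 | 1-{2-[(1R)-1-{3-[(1S)-1-hydroxyethyl]phenyl}ethoxy]-4-methoxyphenyl}ethanone | CC(=O)c1ccc(OC)cc1O[C@H](C)c1cccc([C@H](C)O)c1 | intermediate
5 | 2',4'-dihydroxyacetophenone | CC(=O)c1ccc(O)cc1O | starting material
6 | 1-{2-[(1R)-1-{3-[(1R)-1-(4-acetyl-3-hydroxyphenoxy)ethyl]phenyl}ethoxy]-4-methoxyphenyl}ethanone (tethered bis-acetophenone) | CC(=O)c1ccc(OC)cc1O[C@H](C)c1cccc(c1)[C@@H](C)Oc1ccc(C(C)=O)c(O)c1 | intermediate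
7 | 4-hydroxybenzaldehyde | O=Cc1ccc(O)cc1 | starting material
8 | tethered bis-chalcone: 4'-O-methylisoliquiritigenin (through O-2') and isoliquiritigenin (through O-4') joined by the (R,R)-1,3-phenylenebis(ethane-1,1-diyl) tether, both enones (E) | COc1ccc(C(=O)/C=C/c2ccc(O)cc2)c(O[C@H](C)c2cccc(c2)[C@@H](C)Oc2ccc(C(=O)/C=C/c3ccc(O)cc3)c(O)c2)c1 | intermediate
9 | bis(quinone methide): the two α-carbons of 8 joined in a 17-membered ring, each β-carbon the exocyclic CH of a 4-oxocyclohexa-2,5-dienylidene; methine of the methoxy half as in 12, the other α-carbon unassigned | COc1ccc2c(c1)O[C@H](C)c1cccc(c1)[C@@H](C)Oc1ccc(c(O)c1)C(=O)C(C=C1C=CC(=O)C=C1)[C@@H](C=C1C=CC(=O)C=C1)C2=O | intermediate (not isolated)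
10 | flavanone quinone methide: the dihydroxy half closed to a 2-(4-hydroxyphenyl)chroman-4-one whose C3 carries the methine of the methoxy half, the second quinone methide intact; C2 and C3 unassigned | COc1ccc2c(c1)O[C@H](C)c1cccc(c1)[C@@H](C)Oc1ccc3c(c1)OC(c1ccc(O)cc1)C(C3=O)[C@@H](C=C1C=CC(=O)C=C1)C2=O | intermediate (not isolated)
11 | spirodienone: cyclopentane made of chromanone C2 and C3, the methine, the (4-hydroxyphenyl)CH carbon and a spiro carbon that is C4 of a cyclohexa-2,5-dienone; transient centres unassigned | COc1ccc2c(c1)O[C@H](C)c1cccc(c1)[C@@H](C)Oc1ccc3c(c1)OC1C(C3=O)[C@H](C2=O)C(c2ccc(O)cc2)C12C=CC(=O)C=C2 | intermediate (not isolated)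
12 | tether-bridged chromone macrocycle: 13 with the ortho-oxygen of its methoxyphenyl ketone and its chromone O7 joined by the (R,R)-1,3-phenylenebis(ethane-1,1-diyl) tether (17-membered ring), (R) at the methine | COc1ccc2c(c1)O[C@H](C)c1cccc(c1)[C@@H](C)Oc1ccc3c(c1)occ(c3=O)[C@H](C2=O)C(c1ccc(O)cc1)c1ccc(O)cc1 | intermediate
13 | 7-hydroxy-3-[(2R)-3-(2-hydroxy-4-methoxyphenyl)-1,1-bis(4-hydroxyphenyl)-3-oxopropan-2-yl]-4H-chromen-4-one | COc1ccc(C(=O)[C@@H](c2coc3cc(O)ccc3c2=O)C(c2ccc(O)cc2)c2ccc(O)cc2)c(O)c1 | target

**Totals**

Total step count: 6. Longest linear sequence: 6 steps (1 → 2 → 4 → 6 → 8 → 12 → 13).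

**Steps most likely to fail**

Step 5 (Proposed new method). What may go wrong:
- the two phenoxyl radicals may combine through a ring carbon ortho to oxygen or through oxygen instead of α to α, or between molecules to give oligomers;
- the quinone methides may be captured by water before the aryl shift;
- the bis(4-hydroxyphenyl)methyl group of the product may be oxidised further;
- the tether may discriminate poorly between the two faces of the methine carbon. The unwanted epimer of 12 might be returned by mild base, since that centre is enolisable.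

Fallback by known reactions only, setting out from paeonol 3 and coming back at 13, with no tether and a late resolution. Benzylation of 3 (BnBr, K2CO3, DMF) gives 1-[2-(benzyloxy)-4-methoxyphenyl]ethanone F1. Claisen–Schmidt condensation with 4-(benzyloxy)benzaldehyde (KOH, EtOH) gives (E)-1-[2-(benzyloxy)-4-methoxyphenyl]-3-[4-(benzyloxy)phenyl]prop-2-en-1-one F2. CuI-catalysed 1,4-addition of 4-(benzyloxy)phenylmagnesium bromide gives 1-[2-(benzyloxy)-4-methoxyphenyl]-3,3-bis[4-(benzyloxy)phenyl]propan-1-one F3. Its lithium enolate (LiN(SiMe3)2, THF, −78 °C) is alkylated by 2-bromo-1-[2,4-bis(benzyloxy)phenyl]ethanone F4, itself made from commercial 2',4'-bis(benzyloxy)acetophenone and PhNMe3Br3, to give the racemic pentabenzyl 1,4-diketone F5. BCl3 at −78 °C removes only the two benzyl groups chelated to a carbonyl oxygen and gives the racemic bis(2-hydroxyaryl) 1,4-diketone F6. Me2NCH(OMe)2 then condenses at the one methylene group α to a 2-hydroxyaryl ketone, and the enaminone closes to the chromone on acidification, giving the racemic tribenzyl chromone F7. Hydrogenolysis (H2, Pd/C) gives racemic 13 F8, which preparative HPLC on an amylose tris(3,5-dimethylphenylcarbamate) phase resolves to 13.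

Step 2. What may go wrong: activation and displacement are slow at a hindered phenol that is hydrogen-bonded to its acetyl group, so that elimination of the benzylic oxyphosphonium ion to the styrene, or its ionisation with loss of configuration, takes over.

Fallback from 2, coming back at 4, with the acetyl group brought in after the ether bond. Mitsunobu etherification of excess 2 with 2-bromo-5-methoxyphenol (PPh3, DIAD), a more acidic phenol without a chelating carbonyl group, gives with the same inversion (1S)-1-{3-[(1R)-1-(2-bromo-5-methoxyphenoxy)ethyl]phenyl}ethanol F9. Stille coupling with tributyl(1-ethoxyvinyl)stannane (PdCl2(PPh3)2, toluene, 100 °C) gives the enol ether (1S)-1-{3-[(1R)-1-[2-(1-ethoxyvinyl)-5-methoxyphenoxy]ethyl]phenyl}ethanol F10, which 1 M HCl hydrolyses on work-up to the methyl ketone 4.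

Step 4. What may go wrong: the aldehyde reacts as its electron-rich phenoxide, so the sequence may stall after the first condensation, and long exposure to base may close the 2'-hydroxychalcone half to the flavanone.

Fallback from 6, coming back at 8, with the aldehyde phenol masked. Condensation of 6 with 4-(tetrahydro-2H-pyran-2-yloxy)benzaldehyde (KOH, EtOH, rt), whose acetal cannot form a phenoxide, gives the bis(tetrahydropyranyl) ether of 8 F11. PPTS in MeOH at 40 °C then removes both acetals without touching the benzylic ethers or the 2'-hydroxychalcone and gives 8.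

**Further compounds**

F1 | step 5 | 1-[2-(benzyloxy)-4-methoxyphenyl]ethanone | CC(=O)c1ccc(OC)cc1OCc1ccccc1
F2 | step 5 | (E)-1-[2-(benzyloxy)-4-methoxyphenyl]-3-[4-(benzyloxy)phenyl]prop-2-en-1-one | COc1ccc(C(=O)/C=C/c2ccc(OCc3ccccc3)cc2)c(OCc2ccccc2)c1
F3 | step 5 | 1-[2-(benzyloxy)-4-methoxyphenyl]-3,3-bis[4-(benzyloxy)phenyl]propan-1-one | COc1ccc(C(=O)CC(c2ccc(OCc3ccccc3)cc2)c2ccc(OCc3ccccc3)cc2)c(OCc2ccccc2)c1
F4 | step 5 | 2-bromo-1-[2,4-bis(benzyloxy)phenyl]ethanone | O=C(CBr)c1ccc(OCc2ccccc2)cc1OCc1ccccc1
F5 | step 5 | racemic 1-[2,4-bis(benzyloxy)phenyl]-4-[2-(benzyloxy)-4-methoxyphenyl]-3-{bis[4-(benzyloxy)phenyl]methyl}butane-1,4-dione | COc1ccc(C(=O)C(CC(=O)c2ccc(OCc3ccccc3)cc2OCc2ccccc2)C(c2ccc(OCc3ccccc3)cc2)c2ccc(OCc3ccccc3)cc2)c(OCc2ccccc2)c1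
F6 | step 5 | racemic 1-[4-(benzyloxy)-2-hydroxyphenyl]-3-{bis[4-(benzyloxy)phenyl]methyl}-4-(2-hydroxy-4-methoxyphenyl)butane-1,4-dione | COc1ccc(C(=O)C(CC(=O)c2ccc(OCc3ccccc3)cc2O)C(c2ccc(OCc3ccccc3)cc2)c2ccc(OCc3ccccc3)cc2)c(O)c1
F7 | step 5 | racemic 7-(benzyloxy)-3-{1,1-bis[4-(benzyloxy)phenyl]-3-(2-hydroxy-4-methoxyphenyl)-3-oxopropan-2-yl}-4H-chromen-4-one | COc1ccc(C(=O)C(c2coc3cc(OCc4ccccc4)ccc3c2=O)C(c2ccc(OCc3ccccc3)cc2)c2ccc(OCc3ccccc3)cc2)c(O)c1
F8 | step 5 | racemic 7-hydroxy-3-[3-(2-hydroxy-4-methoxyphenyl)-1,1-bis(4-hydroxyphenyl)-3-oxopropan-2-yl]-4H-chromen-4-one (racemic 13) | COc1ccc(C(=O)C(c2coc3cc(O)ccc3c2=O)C(c2ccc(O)cc2)c2ccc(O)cc2)c(O)c1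
F9 | step 2 | (1S)-1-{3-[(1R)-1-(2-bromo-5-methoxyphenoxy)ethyl]phenyl}ethanol | COc1ccc(Br)c(O[C@H](C)c2cccc([C@H](C)O)c2)c1
F10 | step 2 | (1S)-1-{3-[(1R)-1-[2-(1-ethoxyvinyl)-5-methoxyphenoxy]ethyl]phenyl}ethanol | C=C(OCC)c1ccc(OC)cc1O[C@H](C)c1cccc([C@H](C)O)c1
F11 | step 4 | bis(tetrahydro-2H-pyran-2-yl) ether of 8 at its two 4-hydroxyphenyl oxygens (mixture at the two acetal carbons) | COc1ccc(C(=O)/C=C/c2ccc(OC3CCCCO3)cc2)c(O[C@H](C)c2cccc(c2)[C@@H](C)Oc2ccc(C(=O)/C=C/c3ccc(OC4CCCCO4)cc3)c(O)c2)c1
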